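**Strategy.** Numbering follows the polyketide chain (C1 = carboxyl carbon). Everything rests on cutting the bond between the oxane ring carbon C7 and the diene carbon C8. The C8–C11 (E,E)-diene next to an oxygenated ring carbon is read as the product of a nickel-catalysed reductive coupling of a methyl-capped 1,3-enyne (C8–C19) with an α-methyl aldehyde (C1–C7). One operation should form C7–C8, the trisubstituted (E)-C8=C9 alkene by syn H/C addition, and the C7 carbinol, with the C10=C11 alkene steering nickel to C8. The oxane is then closed by oxa-Michael addition of the C7 hydroxyl onto the C2=C3 enoate, and the C18 hydroxyl finally directs the epoxidation.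

Key step: step 15

The enantiomer of neomenthyldiphenylphosphine that delivers the 7S carbinol is used in step 15.

**Fragment A (C1–C7)**

Step 1
Reactants: 1 (S)-β-citronellene, (3S)-3,7-dimethylocta-1,6-diene
Product: 3 (4S)-4-methylhex-5-enal, via trisubstituted epoxide 2 (not isolated)
Conditions: mCPBA (1.0 equiv), NaHCO3, CH2Cl2, 0 °C; then H5IO6, THF/H2O, 0 °C to rt
Reagents that add atoms: mCPBA, O=C(OO)c1cccc(Cl)c1
Why: Prilezhaev epoxidation is far faster at the electron-rich trisubstituted alkene than at the vinyl group, and periodic acid then hydrolyses and cleaves the epoxide (glycol cleavage) to the aldehyde, the stereocentre coming unchanged from 1.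

Step 2
Reactants: 3 (4S)-4-methylhex-5-enal
Product: 4 methyl (2E,6S)-6-methylocta-2,7-dienoate
Conditions: Ph3P=CHCO2Me, CH2Cl2, rt
Reagents that add atoms: methyl (triphenylphosphoranylidene)acetate, COC(=O)C=P(c1ccccc1)(c1ccccc1)c1ccccc1
Why: Wittig olefination with the stabilised ylide should give the (E)-enoate, and the stereocentre is remote from the aldehyde.

Step 3
Reactants: 4 methyl (2E,6S)-6-methylocta-2,7-dienoate
Product: 6 methyl (2E,6S)-6-methyl-7-oxohept-2-enoate, via terminal ozonide 5 (not isolated)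
Conditions: O3, CH2Cl2, −78 °C (Sudan Red 7B end point); PPh3, −78 °C to rt
Reagents that add atoms: ozone, [O-][O+]=O
Why: Ozonolysis with a dye end point should cleave the electron-rich monosubstituted alkene much faster than the electron-poor enoate, and the neutral phosphine reduction of the ozonide should not epimerise the new α-methyl aldehyde.

**Fragment B (C8–C19)**

Step 4
Reactants: 7 methyl (R)-lactate
Product: 8 (2R)-2-hydroxy-N-methoxy-N-methylpropanamide
Conditions: MeNH(OMe)·HCl, iPrMgCl, THF, −20 to 0 °C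
Reagents that add atoms: N,O-dimethylhydroxylamine hydrochloride, CNOC.Cl
Why: Aminolysis of the ester by the magnesium amide of N,O-dimethylhydroxylamine gives the N-methoxy-N-methylamide, the magnesium alkoxide of the free hydroxyl shielding the α-centre from enolisation.

Step 5
Reactants: 8 (2R)-2-hydroxy-N-methoxy-N-methylpropanamide
Product: 9 (2R)-2-hydroxypentan-3-one
Conditions: EtMgBr (2.5 equiv), THF, 0 °C to rt; aq. NH4Cl
Reagents that add atoms: ethylmagnesium bromide, CC[Mg]Br
Why: Grignard addition to the N-methoxy-N-methylamide stops at the ketone because the magnesium-chelated tetrahedral adduct survives until work-up.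

Step 6
Reactants: 9 (2R)-2-hydroxypentan-3-one
Product: 10 (2R)-3-oxopentan-2-yl benzoate
Conditions: Bz2O, DMAP (cat.), iPr2NEt, CH2Cl2, rt
Reagents that add atoms: benzoic anhydride, O=C(OC(=O)c1ccccc1)c1ccccc1
Why: DMAP-catalysed acylation under mild amine base installs the benzoate that later directs the aldol, without epimerising the α-keto centre.

Step 7
Reactants: 10 (2R)-3-oxopentan-2-yl benzoate; 11 methacrolein
Product: 14 (2R,4S,5R)-5-hydroxy-4,6-dimethyl-3-oxohept-6-en-2-yl benzoate, via enol borinate 12 (not isolated), via boron aldolate 13 (not isolated)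
Conditions: (c-C6H11)2BCl, Me2NEt, Et2O, −78 to 0 °C; 11, −78 to −20 °C; H2O2, MeOH, pH 7 buffer, 0 °C
Reagents that add atoms: chlorodicyclohexylborane, ClB(C1CCCCC1)C1CCCCC1 (its boron stays only in 12 and 13)
Why: Boron-mediated anti-aldol: the (E)-enol borinate reacts through a chair transition state steered by the α'-benzoyloxy centre (formyl C–H to benzoate carbonyl contact, allylic strain minimised), setting C16 and C15 as the 15,16-anti adduct with the C16 methyl syn to the C18 benzoate.

Step 8
Reactants: 14 (2R,4S,5R)-5-hydroxy-4,6-dimethyl-3-oxohept-6-en-2-yl benzoate; 15 propanal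
Product: 16 (2R,3R,4R,5R)-3-hydroxy-4,6-dimethyl-5-(propanoyloxy)hept-6-en-2-yl benzoate
Conditions: SmI2 (0.3 equiv), EtCHO (8 equiv), THF, −20 °C
Reagents that add atoms: none
Why: Evans–Tishchenko reduction: the samarium-bound hemiacetal of propanal delivers hydride intramolecularly through a chair-like bicyclic transition state, giving the 15,17-anti relationship (17R) with the propanoyl group on O15 and O17 free.

Step 9
Reactants: 16 (2R,3R,4R,5R)-3-hydroxy-4,6-dimethyl-5-(propanoyloxy)hept-6-en-2-yl benzoate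
Product: 17 (2R,3R,4S,5R)-3-methoxy-4,6-dimethyl-5-(propanoyloxy)hept-6-en-2-yl benzoate
Conditions: Me3OBF4, 1,8-bis(dimethylamino)naphthalene, CH2Cl2, 0 °C to rt
Reagents that add atoms: trimethyloxonium tetrafluoroborate, C[O+](C)C.F[B-](F)(F)F
Why: O-Alkylation by the oxonium salt with a non-nucleophilic proton scavenger avoids alkoxide formation and hence migration of the neighbouring benzoate or propanoate.

Step 10
Reactants: 17 (2R,3R,4S,5R)-3-methoxy-4,6-dimethyl-5-(propanoyloxy)hept-6-en-2-yl benzoate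
Product: 20 (2S,4E,6S,7R,8R)-8-(benzoyloxy)-7-methoxy-2,4,6-trimethylnon-4-enoic acid, via silyl ketene acetal 18 (not isolated), via trimethylsilyl ester 19 (not isolated)
Conditions: LiN(iPr)2, TMSCl/Et3N (in situ quench), THF, −78 °C; then rt to 50 °C; dilute aq. HCl
Reagents that add atoms: chlorotrimethylsilane, C[Si](C)(C)Cl (its silicon stays only in 18 and 19)
Why: Ireland–Claisen rearrangement: kinetic enolisation in THF gives the (E)-silyl ketene acetal (methyl cis to the allylic oxygen), and the chair transition state with the C16 chain equatorial should give the (14E)-alkene and relay the C15 configuration to C12 (12S).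

Step 11
Reactants: 20 (2S,4E,6S,7R,8R)-8-(benzoyloxy)-7-methoxy-2,4,6-trimethylnon-4-enoic acid
Product: 21 (2S,4E,6S,7R,8R)-7-methoxy-2,4,6-trimethylnon-4-ene-1,8-diol
Conditions: LiAlH4, THF, 0 °C to rt; aq. potassium sodium tartrate
Reagents that add atoms: none
Why: Hydride reduction converts the acid into the primary alcohol and removes the benzoate in the same operation, no stereocentre being touched.

Step 12
Reactants: 21 (2S,4E,6S,7R,8R)-7-methoxy-2,4,6-trimethylnon-4-ene-1,8-diol
Product: 22 (2S,4E,6S,7R,8R)-8-hydroxy-7-methoxy-2,4,6-trimethylnon-4-enal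
Conditions: TEMPO (10 mol %), PhI(OAc)2, CH2Cl2, rt
Reagents that add atoms: none
Why: Oxoammonium (TEMPO) oxidation is selective for the primary alcohol over the secondary C18 hydroxyl and, being non-basic, should not epimerise C12.

Step 13
Reactants: 22 (2S,4E,6S,7R,8R)-8-hydroxy-7-methoxy-2,4,6-trimethylnon-4-enal
Product: 23 (2R,3R,4S,5E,8S,9E)-10-iodo-3-methoxy-4,6,8-trimethyldeca-5,9-dien-2-ol
Conditions: CrCl2 (8 equiv), CHI3 (3 equiv), THF/1,4-dioxane, 0 °C to rt
Reagents that add atoms: iodoform, IC(I)I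
Why: Takai olefination with the geminal dichromium species from iodoform should give the (E)-vinyl iodide under non-basic conditions that tolerate the free hydroxyl and the α-stereocentre.

Step 14
Reactants: 23 (2R,3R,4S,5E,8S,9E)-10-iodo-3-methoxy-4,6,8-trimethyldeca-5,9-dien-2-ol; 24 propyne
Product: 25 (2R,3R,4S,5E,8S,9E)-3-methoxy-4,6,8-trimethyltrideca-5,9-dien-11-yn-2-ol
Conditions: PdCl2(PPh3)2 (5 mol %), CuI (10 mol %), iPr2NH, THF, rt
Reagents that add atoms: none
Why: Sonogashira coupling joins the vinyl iodide and propyne with retention of the (E)-alkene geometry.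

**Union and endgame**

Step 15
Reactants: 6 methyl (2E,6S)-6-methyl-7-oxohept-2-enoate; 25 (2R,3R,4S,5E,8S,9E)-3-methoxy-4,6,8-trimethyltrideca-5,9-dien-11-yn-2-ol
Product: 27 methyl (2E,6S,7S,8E,10E,12S,14E,16S,17R,18R)-7,18-dihydroxy-17-methoxy-6,8,12,14,16-pentamethylnonadeca-2,8,10,14-tetraenoate, via diethylboryl ether 26 (not isolated)
Conditions: Ni(cod)2 (10 mol %), neomenthyldiphenylphosphine (20 mol %, enantiomer giving the 7S carbinol), Et3B (2.5 equiv), EtOAc/DMI (1:1), rt; aq. NH4Cl
Reagents that add atoms: triethylborane, CCB(CC)CC (its boron stays only in 26)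
Why: Zerovalent nickel binds the alkyne and the aldehyde and undergoes oxidative cyclisation to an oxanickelacyclopentene in which C8 is bonded to the carbonyl carbon; ethyl transfer from Et3B, β-hydride elimination (loss of ethene) and C–H reductive elimination place H on C9 syn to the new C7–C8 bond, so the (8E) geometry follows from the syn addition. The closest known reaction type is the nickel-catalysed, borane-mediated reductive coupling of conjugated 1,3-enynes with aldehydes, used here on the same bond type. No ring is closed in this step. The new C7 stereocentre is controlled by the chiral monophosphine on nickel, which must deliver the alkyne carbon to the Re face of the aldehyde; the C6 centre distinguishes only a methyl from a primary alkyl chain and so exerts little opposing bias. Regioselectivity (bond at C8, not C9) is secured by coordination of the conjugated C10=C11 alkene to nickel and by the small methyl cap on C8; chemoselectivity for the aldehyde over the enoate rests on the faster oxidative cyclisation of aldehydes, and the free C18 hydroxyl and the isolated C14=C15 alkene should be inert.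

Step 16
Reactants: 27 methyl (2E,6S,7S,8E,10E,12S,14E,16S,17R,18R)-7,18-dihydroxy-17-methoxy-6,8,12,14,16-pentamethylnonadeca-2,8,10,14-tetraenoate
Product: 28 methyl 2-[(2R,5S,6S)-6-[(2E,4E,6S,8E,10S,11R,12R)-12-hydroxy-11-methoxy-6,8,10-trimethyltrideca-2,4,8-trien-2-yl]-5-methyloxan-2-yl]acetate
Conditions: KOtBu (0.3 equiv), THF, −20 to 0 °C
Reagents that add atoms: none
Why: Intramolecular oxa-Michael addition (6-exo-trig) of the C7 alkoxide to the enoate is reversible under alkoxide catalysis, so C3 should be set under thermodynamic control as the 2,6-cis oxane with all three ring substituents equatorial (3R).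

Step 17
Reactants: 28 methyl 2-[(2R,5S,6S)-6-[(2E,4E,6S,8E,10S,11R,12R)-12-hydroxy-11-methoxy-6,8,10-trimethyltrideca-2,4,8-trien-2-yl]-5-methyloxan-2-yl]acetate
Product: 29 2-[(2R,5S,6S)-6-[(2E,4E,6S,8E,10S,11R,12R)-12-hydroxy-11-methoxy-6,8,10-trimethyltrideca-2,4,8-trien-2-yl]-5-methyloxan-2-yl]acetic acid
Conditions: LiOH, THF/MeOH/H2O, rt; then 1 M HCl to pH 4
Reagents that add atoms: lithium hydroxide, [Li+].[OH-]
Why: Saponification of the methyl ester under mild hydroxide conditions should leave the β-alkoxy ester linkage, the diene and the methyl ether intact.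

Step 18
Reactants: 29 2-[(2R,5S,6S)-6-[(2E,4E,6S,8E,10S,11R,12R)-12-hydroxy-11-methoxy-6,8,10-trimethyltrideca-2,4,8-trien-2-yl]-5-methyloxan-2-yl]acetic acid
Product: 30 herboxidiene
Conditions: VO(acac)2 (10 mol %), tBuOOH (decane), CH2Cl2, −15 to 0 °C
Reagents that add atoms: tert-butyl hydroperoxide, CC(C)(C)OO
Why: Hydroxyl-directed epoxidation: the vanadate ester of the bis-homoallylic C18 hydroxyl delivers the peroxide oxygen to one face of the C14=C15 alkene through a chair-like transition state with the C16 methyl and C17 methoxy groups pseudo-equatorial, which should give the (14R,15R)-epoxide and leave the remote diene untouched.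

**Compound list**

1 | (S)-β-citronellene, (3S)-3,7-dimethylocta-1,6-diene | C=C[C@@H](C)CCC=C(C)C | starting material
2 | 2,2-dimethyl-3-[(3S)-3-methylpent-4-en-1-yl]oxirane (epimers at the oxirane carbon) | C=C[C@@H](C)CCC1OC1(C)C | intermediate (not isolated)
3 | (4S)-4-methylhex-5-enal | C=C[C@@H](C)CCC=O | intermediate
4 | methyl (2E,6S)-6-methylocta-2,7-dienoate | C=C[C@@H](C)CC/C=C/C(=O)OC | intermediate
5 | methyl (2E,6S)-6-(1,2,4-trioxolan-3-yl)hept-2-enoate (epimers at the trioxolane carbon) | O1COOC1[C@@H](C)CC/C=C/C(=O)OC | intermediate (not isolated)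
6 | methyl (2E,6S)-6-methyl-7-oxohept-2-enoate (fragment A) | O=C[C@@H](C)CC/C=C/C(=O)OC | intermediate
7 | methyl (R)-lactate, methyl (2R)-2-hydroxypropanoate | COC(=O)[C@@H](C)O | starting material
8 | (2R)-2-hydroxy-N-methoxy-N-methylpropanamide | CON(C)C(=O)[C@@H](C)O | intermediate
9 | (2R)-2-hydroxypentan-3-one | CCC(=O)[C@@H](C)O | intermediate
10 | (2R)-3-oxopentan-2-yl benzoate | CCC(=O)[C@@H](C)OC(=O)c1ccccc1 | intermediate
11 | methacrolein, 2-methylprop-2-enal | CC(=C)C=O | starting material
12 | (2R,3E)-3-[(dicyclohexylboranyl)oxy]pent-3-en-2-yl benzoate | C/C=C(/OB(C1CCCCC1)C1CCCCC1)[C@@H](C)OC(=O)c1ccccc1 | intermediate (not isolated)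
13 | (2R,4S,5R)-5-[(dicyclohexylboranyl)oxy]-4,6-dimethyl-3-oxohept-6-en-2-yl benzoate | C[C@@H](OC(=O)c1ccccc1)C(=O)[C@@H](C)[C@@H](OB(C1CCCCC1)C1CCCCC1)C(C)=C | intermediate (not isolated)
14 | (2R,4S,5R)-5-hydroxy-4,6-dimethyl-3-oxohept-6-en-2-yl benzoate | C[C@@H](OC(=O)c1ccccc1)C(=O)[C@@H](C)[C@@H](O)C(C)=C | intermediate
15 | propanal | CCC=O | starting material
16 | (2R,3R,4R,5R)-3-hydroxy-4,6-dimethyl-5-(propanoyloxy)hept-6-en-2-yl benzoate | C[C@@H](OC(=O)c1ccccc1)[C@H](O)[C@@H](C)[C@@H](OC(=O)CC)C(C)=C | intermediate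
17 | (2R,3R,4S,5R)-3-methoxy-4,6-dimethyl-5-(propanoyloxy)hept-6-en-2-yl benzoate | C[C@@H](OC(=O)c1ccccc1)[C@H](OC)[C@@H](C)[C@@H](OC(=O)CC)C(C)=C | intermediate
18 | (E)-trimethylsilyl ketene acetal of 17 (methyl cis to the allylic oxygen) | C[C@@H](OC(=O)c1ccccc1)[C@H](OC)[C@@H](C)[C@@H](O/C(O[Si](C)(C)C)=C\C)C(C)=C | intermediate (not isolated)
19 | trimethylsilyl (2S,4E,6S,7R,8R)-8-(benzoyloxy)-7-methoxy-2,4,6-trimethylnon-4-enoate | C[C@@H](OC(=O)c1ccccc1)[C@H](OC)[C@@H](C)/C=C(\C)C[C@H](C)C(=O)O[Si](C)(C)C | intermediate (not isolated)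
20 | (2S,4E,6S,7R,8R)-8-(benzoyloxy)-7-methoxy-2,4,6-trimethylnon-4-enoic acid | C[C@@H](OC(=O)c1ccccc1)[C@H](OC)[C@@H](C)/C=C(\C)C[C@H](C)C(=O)O | intermediate
21 | (2S,4E,6S,7R,8R)-7-methoxy-2,4,6-trimethylnon-4-ene-1,8-diol | C[C@@H](O)[C@H](OC)[C@@H](C)/C=C(\C)C[C@H](C)CO | intermediate
22 | (2S,4E,6S,7R,8R)-8-hydroxy-7-methoxy-2,4,6-trimethylnon-4-enal | C[C@@H](O)[C@H](OC)[C@@H](C)/C=C(\C)C[C@H](C)C=O | intermediate
23 | (2R,3R,4S,5E,8S,9E)-10-iodo-3-methoxy-4,6,8-trimethyldeca-5,9-dien-2-ol | C[C@@H](O)[C@H](OC)[C@@H](C)/C=C(\C)C[C@H](C)/C=C/I | intermediate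
24 | propyne | CC#C | starting material
25 | (2R,3R,4S,5E,8S,9E)-3-methoxy-4,6,8-trimethyltrideca-5,9-dien-11-yn-2-ol (fragment B) | C[C@@H](O)[C@H](OC)[C@@H](C)/C=C(\C)C[C@H](C)/C=C/C#CC | intermediate
26 | 7-O-diethylboryl ether of 27 | CO[C@H]([C@@H](C)/C=C(\C)C[C@H](C)/C=C/C=C(\C)[C@@H](OB(CC)CC)[C@@H](C)CC/C=C/C(=O)OC)[C@@H](C)O | intermediate (not isolated)
27 | methyl (2E,6S,7S,8E,10E,12S,14E,16S,17R,18R)-7,18-dihydroxy-17-methoxy-6,8,12,14,16-pentamethylnonadeca-2,8,10,14-tetraenoate | CO[C@H]([C@@H](C)/C=C(\C)C[C@H](C)/C=C/C=C(\C)[C@@H](O)[C@@H](C)CC/C=C/C(=O)OC)[C@@H](C)O | intermediate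
28 | methyl 2-[(2R,5S,6S)-6-[(2E,4E,6S,8E,10S,11R,12R)-12-hydroxy-11-methoxy-6,8,10-trimethyltrideca-2,4,8-trien-2-yl]-5-methyloxan-2-yl]acetate | CO[C@H]([C@@H](C)/C=C(\C)C[C@H](C)/C=C/C=C(\C)[C@H]1O[C@@H](CC(=O)OC)CC[C@@H]1C)[C@@H](C)O | intermediate
29 | 2-[(2R,5S,6S)-6-[(2E,4E,6S,8E,10S,11R,12R)-12-hydroxy-11-methoxy-6,8,10-trimethyltrideca-2,4,8-trien-2-yl]-5-methyloxan-2-yl]acetic acid | CO[C@H]([C@@H](C)/C=C(\C)C[C@H](C)/C=C/C=C(\C)[C@H]1O[C@@H](CC(=O)O)CC[C@@H]1C)[C@@H](C)O | intermediate
30 | herboxidiene, 2-[(2R,5S,6S)-6-[(2E,4E,6S)-7-[(2R,3R)-3-[(2R,3R,4R)-4-hydroxy-3-methoxypentan-2-yl]-2-methyloxiran-2-yl]-6-methylhepta-2,4-dien-2-yl]-5-methyloxan-2-yl]acetic acid | CO[C@H]([C@@H](C)[C@H]1O[C@]1(C)C[C@H](C)/C=C/C=C(\C)[C@H]1O[C@@H](CC(=O)O)CC[C@@H]1C)[C@@H](C)O | target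

**Step count.** Total: 18 steps. Longest linear sequence: 15 steps (steps 4 to 18, from methyl (R)-lactate).

**Steps most likely to fail**

1. Step 15. The chiral phosphine may give poor facial selectivity at the aldehyde, and the enoate or the product diene may compete for zerovalent nickel. The fallback sets out from 25 (with 6 as partner) and comes back at 27. Hydrozirconation of the alkyne of 25 with Cp2Zr(H)Cl (excess, one equivalent being consumed by the hydroxyl) followed by iodinolysis should give (2R,3R,4S,5E,8S,9E,11E)-12-iodo-3-methoxy-4,6,8-trimethyltrideca-5,9,11-trien-2-ol F1. A catalytic asymmetric Nozaki–Hiyama–Kishi coupling of this iodide with aldehyde 6 (CrCl2, NiCl2 cat., chiral sulfonamide ligand, base) is chemoselective for aldehydes over enoates, tolerates the free hydroxyl and sets C7 under ligand control, giving 27.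

2. Step 10. The amide base may attack the benzoate, and incomplete control of ketene acetal geometry or a competing boat transition state would erode the C12 ratio. The fallback sets out from 17 and comes back at 21. Methanolysis (K2CO3, MeOH) removes both esters to give (2R,3R,4S,5R)-3-methoxy-4,6-dimethylhept-6-ene-2,5-diol F2. Eschenmoser–Claisen rearrangement with 1,1-dimethoxy-N,N-dimethylpropan-1-amine (xylene, 140 °C) needs no strong base, and only the allylic hydroxyl can rearrange. Allylic strain fixes the N,O-ketene acetal geometry with methyl cis to the allylic oxygen, so the same chair should give (2S,4E,6S,7R,8R)-8-hydroxy-7-methoxy-N,N,2,4,6-pentamethylnon-4-enamide F3. Reduction of the amide with LiNH2BH3 gives diol 21.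

3. Step 8. Divalent samarium may reductively cleave the α-benzoyloxy ketone before the active catalyst forms, and acyl groups may migrate between O15, O17 and O18. The fallback sets out from 14 and comes back at 21. Evans–Saksena reduction (Me4NBH(OAc)3, MeCN/AcOH, −30 °C) should give the 15,17-anti diol (2R,3R,4S,5R)-3,5-dihydroxy-4,6-dimethylhept-6-en-2-yl benzoate F4. Eschenmoser–Claisen rearrangement as above gives (2R,3R,4S,5E,8S)-9-(dimethylamino)-3-hydroxy-4,6,8-trimethyl-9-oxonon-5-en-2-yl benzoate F5. O-Methylation (Me3OBF4, 1,8-bis(dimethylamino)naphthalene) gives (2R,3R,4S,5E,8S)-9-(dimethylamino)-3-methoxy-4,6,8-trimethyl-9-oxonon-5-en-2-yl benzoate F6. LiNH2BH3 then reduces the amide to the primary alcohol and cleaves the benzoate, giving 21.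

**Further compounds**

F1 | step 15 | (2R,3R,4S,5E,8S,9E,11E)-12-iodo-3-methoxy-4,6,8-trimethyltrideca-5,9,11-trien-2-ol | C[C@@H](O)[C@H](OC)[C@@H](C)/C=C(\C)C[C@H](C)/C=C/C=C(\C)I
F2 | step 10 | (2R,3R,4S,5R)-3-methoxy-4,6-dimethylhept-6-ene-2,5-diol | C[C@@H](O)[C@H](OC)[C@@H](C)[C@@H](O)C(C)=C
F3 | step 10 | (2S,4E,6S,7R,8R)-8-hydroxy-7-methoxy-N,N,2,4,6-pentamethylnon-4-enamide | C[C@@H](O)[C@H](OC)[C@@H](C)/C=C(\C)C[C@H](C)C(=O)N(C)C
F4 | step 8 | (2R,3R,4S,5R)-3,5-dihydroxy-4,6-dimethylhept-6-en-2-yl benzoate | C[C@@H](OC(=O)c1ccccc1)[C@H](O)[C@@H](C)[C@@H](O)C(C)=C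
F5 | step 8 | (2R,3R,4S,5E,8S)-9-(dimethylamino)-3-hydroxy-4,6,8-trimethyl-9-oxonon-5-en-2-yl benzoate | C[C@@H](OC(=O)c1ccccc1)[C@H](O)[C@@H](C)/C=C(\C)C[C@H](C)C(=O)N(C)C
F6 | step 8 | (2R,3R,4S,5E,8S)-9-(dimethylamino)-3-methoxy-4,6,8-trimethyl-9-oxonon-5-en-2-yl benzoate | C[C@@H](OC(=O)c1ccccc1)[C@H](OC)[C@@H](C)/C=C(\C)C[C@H](C)C(=O)N(C)C
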